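**Plan**

- Guaiane locants are used throughout: C1–C5 is the cyclopentenone (C3 carbonyl, C4=C5), C5–C10 plus C1 is the seven-membered ring, and C11 sits on C7. The enabling feature is that C8 carries an oxygen, C7 a carboxyl-derived carbon (C11), C10 a methyl next to C1, and C5 can hold a temporary oxygen β to the C3 carbonyl. That is the substitution pattern of an 8-oxabicyclo[3.2.1]oct-3-en-2-one made from a 3-oxidopyrylium and an acrylate.
- Retrosynthesis: remove the two esters; re-close a C5–O–C8 ether onto the C4=C5 enone (reverse of an E1cB opening); open the five-membered ring at C2=C3 (metathesis) and C1–C2 (vinyl addition); cut C5–C6 and C7–C8 of the oxygen-bridged seven-membered ring.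
- Forward: furan → pyranone → (5+2) cycloaddition gives the bridged seven-membered ring → the five-membered ring is closed by vinyl addition, metathesis and oxidative transposition → the bridge is opened and the two esters are installed.
- Stereochemistry: the C4 centre from an asymmetric crotylboration biases the face of the cycloaddition (C5/C8) and is erased at the end. C7 and C10 are set by equilibration on the bicycle (exo, equatorial). C1 is set by hydrogenation from the bridge-oxygen face. C8 is carried inside the bridge.

Key step: step 4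

Remark: (R)-TRIP is assumed to direct crotyl transfer to the Re face of the aldehyde; the lactol and its acetate are anomeric mixtures, which is immaterial because that carbon becomes planar in the ylide.

**Step 1**
Reactants: 1 3-methylfuran-2-carbaldehyde; 2 (E)-crotylboronic acid pinacol ester
Product: 4 (1R,2R)-2-methyl-1-(3-methylfuran-2-yl)but-3-en-1-ol, via pinacol borate ester 3 (not isolated)
Conditions: (R)-TRIP (5 mol %), toluene, −30 °C; then H2O
Reagents that add atoms: none
Why: Chiral phosphoric acid-catalysed crotylboration through a closed chair (Zimmerman–Traxler) transition state; the (E)-boronate gives the anti adduct and the acid selects the Re face, setting (1R,2R), of which only the methyl-bearing centre (future C4) must persist.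

**Step 2**
Reactants: 4 (1R,2R)-2-methyl-1-(3-methylfuran-2-yl)but-3-en-1-ol
Product: 5 (2R)-2-[(2R)-but-3-en-2-yl]-6-hydroxy-4-methyl-2H-pyran-3(6H)-one
Conditions: NBS, NaHCO3, THF/H2O (4:1), 0 °C
Reagents that add atoms: water, O
Why: Achmatowicz rearrangement; the electron-rich furan should be oxidised well before the terminal alkene, the resulting cis-enedione closes onto the carbinol oxygen, and both carbon stereocentres are untouched.

**Step 3**
Reactants: 5 (2R)-2-[(2R)-but-3-en-2-yl]-6-hydroxy-4-methyl-2H-pyran-3(6H)-one
Product: 6 (2R)-6-acetoxy-2-[(2R)-but-3-en-2-yl]-4-methyl-2H-pyran-3(6H)-one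
Conditions: Ac2O, pyridine, DMAP (cat.), CH2Cl2, −20 → 0 °C
Reagents that add atoms: acetic anhydride, CC(=O)OC(C)=O
Why: Standard O-acylation of the lactol turns the anomeric hydroxyl into the leaving group needed for ylide formation; low temperature avoids premature elimination.

**Step 4**
Reactants: 6 (2R)-6-acetoxy-2-[(2R)-but-3-en-2-yl]-4-methyl-2H-pyran-3(6H)-one; 7 methyl acrylate
Product: 9 methyl (1S,5R)-1-[(2R)-but-3-en-2-yl]-3-methyl-2-oxo-8-oxabicyclo[3.2.1]oct-3-ene-6-carboxylate (both C6 epimers), via oxidopyrylium ylide 8 (not isolated)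
Conditions: methyl acrylate (10 equiv), Et3N (1.5 equiv), CH2Cl2, 25 → 40 °C
Reagents that add atoms: none
Why: Et3N enolises the ketone of 6 and acetate departs, so the two stereogenic ring carbons become planar in the 3-oxidopyrylium 8, which adds the acrylate in a concerted, asynchronous (5+2) dipolar cycloaddition; this is the established intermolecular oxidopyrylium–acrylate route to 8-oxabicyclo[3.2.1]oct-3-en-2-ones. The seven-membered carbocycle closes intermolecularly through the two new bonds C5–C6 and C7–C8, made on one face of the ylide, with the former pyran oxygen left as the one-atom C5–O–C8 bridge. Regiochemistry follows from the polarisation of the ylide: the terminus beside the oxido carbon (C5, largest HOMO coefficient) pairs with the unsubstituted β-carbon of the acrylate, so the ester ends on C7 beside C8. C5 and C8 are locked relative to each other by the bridge; their absolute sense should come from the C4 centre, whose C–H is expected to lie in the ylide plane toward the oxido oxygen (allylic strain), so that the acrylate bonds to C5 anti to the C4 methyl. C7 forms as an endo/exo mixture that step 5 levels. Because methyl and vinyl differ little in size the facial bias is expected to be modest, so the wrong-face adducts are removed by chromatography here or at 12; excess acrylate suppresses ylide dimerisation.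

**Step 5**
Reactants: 9 methyl (1S,5R)-1-[(2R)-but-3-en-2-yl]-3-methyl-2-oxo-8-oxabicyclo[3.2.1]oct-3-ene-6-carboxylate (both C6 epimers)
Product: 12 methyl (1S,3S,5R,6S)-1-[(2R)-but-3-en-2-yl]-3-methyl-2-oxo-8-oxabicyclo[3.2.1]octane-6-carboxylate, via lithium enolate 10 (not isolated), via unequilibrated keto ester 11 (not isolated)
Conditions: LiBH(s-Bu)3 (1.05 equiv), THF, −78 °C; then MeOH, NaOMe (0.5 equiv), −78 → 50 °C
Reagents that add atoms: none
Why: Conjugate hydride reduction of an enone with an unsubstituted β-carbon and a hindered carbonyl (quaternary C5), leaving ester and vinyl alone; methoxide then equilibrates C10 (via the ketone enolate) and C7 (via the ester enolate) to the thermodynamic isomer with the methyl equatorial on the chair oxanone and the ester exo, both cis to the oxygen bridge.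

**Step 6**
Reactants: 12 methyl (1S,3S,5R,6S)-1-[(2R)-but-3-en-2-yl]-3-methyl-2-oxo-8-oxabicyclo[3.2.1]octane-6-carboxylate
Product: 13 methyl (1S,3S,5R,6S)-1-[(2R)-but-3-en-2-yl]-2-ethenyl-2-hydroxy-3-methyl-8-oxabicyclo[3.2.1]octane-6-carboxylate
Conditions: CH2=CHMgBr (3 equiv), CeCl3 (3 equiv), THF, −78 °C
Reagents that add atoms: vinylmagnesium bromide, C=C[Mg]Br
Why: Organocerium 1,2-addition, which tolerates hindered enolisable ketones and should leave the methyl ester alone at −78 °C; vinyl should enter axially from the bridge-oxygen face (the other face is blocked by the ethano bridge), and this C1 centre is destroyed in step 9, so either epimer serves.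

**Step 7**
Reactants: 13 methyl (1S,3S,5R,6S)-1-[(2R)-but-3-en-2-yl]-2-ethenyl-2-hydroxy-3-methyl-8-oxabicyclo[3.2.1]octane-6-carboxylate
Product: 14 (1S,3S,5R,6S)-1-[(2R)-but-3-en-2-yl]-2-ethenyl-6-(2-hydroxypropan-2-yl)-3-methyl-8-oxabicyclo[3.2.1]octan-2-ol
Conditions: MeLi (4 equiv), THF, −78 → 0 °C
Reagents that add atoms: methyllithium, [Li]C
Why: Double addition of methyllithium to the ester (via the methyl ketone) builds C11 with its two methyls; addition should outpace α-deprotonation at C7, whose configuration is kept.

**Step 8**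
Reactants: 14 (1S,3S,5R,6S)-1-[(2R)-but-3-en-2-yl]-2-ethenyl-6-(2-hydroxypropan-2-yl)-3-methyl-8-oxabicyclo[3.2.1]octan-2-ol
Product: 15 5,8-epoxyguai-2-ene-1,11-diol
Conditions: second-generation Grubbs catalyst (5 mol %), CH2Cl2, 40 °C
Reagents that add atoms: none
Why: Ring-closing metathesis of the 1,6-diene (axial vinyl on C1, equatorial butenyl on C5) closes the five-membered ring as the C2=C3 alkene with loss of ethene; free tertiary alcohols are tolerated.

**Step 9**
Reactants: 15 5,8-epoxyguai-2-ene-1,11-diol
Product: 16 5,8-epoxy-11-hydroxyguai-1-en-3-one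
Conditions: pyridinium chlorochromate [C5H5NH][CrO3Cl] (3 equiv), 4 Å MS, CH2Cl2, 23 °C
Reagents that add atoms: none
Why: Dauben–Babler oxidative 1,3-transposition; the chromate ester of the tertiary allylic alcohol shifts from C1 to C3 and is oxidised to the C3 ketone with the alkene at C1=C2, while the non-allylic tertiary C11 hydroxyl cannot be oxidised.

**Step 10**
Reactants: 16 5,8-epoxy-11-hydroxyguai-1-en-3-one
Product: 17 5,8-epoxy-11-hydroxyguaian-3-one
Conditions: H2 (1 atm), 10% Pd/C, EtOAc, 23 °C
Reagents that add atoms: none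
Why: Heterogeneous hydrogenation of the enone; hydrogen should reach C1 from the face of the bridge oxygen, because the opposite face is screened by the C6 methylene of the ethano bridge and by the C4 methyl, which sits trans to the bridge oxygen by the choice of the crotylboration product. This sets H-1 cis to the bridge, as in the target.

**Step 11**
Reactants: 17 5,8-epoxy-11-hydroxyguaian-3-one
Product: 18 (1R,7S,8R,10S)-8,11-dihydroxyguai-4-en-3-one
Conditions: NaOMe (0.3 equiv), MeOH, 0 → 23 °C
Reagents that add atoms: none
Why: E1cB elimination (retro-oxa-Michael); the C3/C4 enolate expels the bridging C5 oxygen, which stands out of the cyclopentanone plane, giving the tetrasubstituted C4=C5 enone and the C8 alcohol with its C–O bond intact. Relief of bicyclic strain and conjugation drive it, the C4 and C5 stereocentres disappear, and a short reaction time avoids epimerising C1 through the dienolate.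

**Step 12**
Reactants: 18 (1R,7S,8R,10S)-8,11-dihydroxyguai-4-en-3-one
Product: 19 (1R,7S,8R,10S)-11-hydroxy-8-(methacryloyloxy)guai-4-en-3-one
Conditions: methacrylic anhydride (1.5 equiv), Et3N, DMAP (0.1 equiv), CH2Cl2, 0 → 23 °C
Reagents that add atoms: methacrylic anhydride, C=C(C)C(=O)OC(=O)C(C)=C
Why: DMAP-catalysed acylation, selective for the secondary C8 hydroxyl over the tertiary C11 hydroxyl on steric grounds.

**Step 13**
Reactants: 19 (1R,7S,8R,10S)-11-hydroxy-8-(methacryloyloxy)guai-4-en-3-one
Product: 20 (1R,7S,8R,10S)-11-acetoxy-8-(methacryloyloxy)guai-4-en-3-one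
Conditions: Ac2O (5 equiv), DMAP (2 equiv), Et3N (5 equiv), CH2Cl2, 40 °C
Reagents that add atoms: acetic anhydride, CC(=O)OC(C)=O
Why: DMAP-mediated acetylation of a tertiary alcohol through the N-acetylpyridinium ion; no stereocentre is touched, and migration of the methacryloyl group to the tertiary oxygen is thermodynamically uphill.

**Compound list**

1 | 3-methylfuran-2-carbaldehyde | Cc1ccoc1C=O | starting material
2 | (E)-crotylboronic acid pinacol ester | C/C=C/CB1OC(C)(C)C(C)(C)O1 | starting material
3 | pinacol borate ester of 4, 2-{[(1R,2R)-2-methyl-1-(3-methylfuran-2-yl)but-3-en-1-yl]oxy}-4,4,5,5-tetramethyl-1,3,2-dioxaborolane | Cc1ccoc1[C@H](OB2OC(C)(C)C(C)(C)O2)[C@H](C)C=C | intermediate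
4 | (1R,2R)-2-methyl-1-(3-methylfuran-2-yl)but-3-en-1-ol | Cc1ccoc1[C@H](O)[C@H](C)C=C | intermediate
5 | (2R)-2-[(2R)-but-3-en-2-yl]-6-hydroxy-4-methyl-2H-pyran-3(6H)-one, both anomers | CC1=CC(O)O[C@H]([C@H](C)C=C)C1=O | intermediate
6 | (2R)-6-acetoxy-2-[(2R)-but-3-en-2-yl]-4-methyl-2H-pyran-3(6H)-one, both anomers | CC1=CC(OC(C)=O)O[C@H]([C@H](C)C=C)C1=O | intermediate
7 | methyl acrylate | C=CC(=O)OC | starting material
8 | 2-[(2R)-but-3-en-2-yl]-4-methylpyrylium-3-olate (oxidopyrylium ylide, formed in the flask) | C=C[C@@H](C)c1[o+]ccc(C)c1[O-] | intermediate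
9 | methyl (1S,5R)-1-[(2R)-but-3-en-2-yl]-3-methyl-2-oxo-8-oxabicyclo[3.2.1]oct-3-ene-6-carboxylate, both C6 epimers (guaiane: C5–O–C8 bridge, C1 ketone, C9=C10, ester on C7) | COC(=O)C1C[C@@]2([C@H](C)C=C)O[C@@H]1C=C(C)C2=O | intermediate
10 | lithium enolate (C1–OLi, C1=C10) from 1,4-reduction of 9, formed in the flask | COC(=O)C1C[C@@]2([C@H](C)C=C)O[C@@H]1CC(C)=C2O[Li] | intermediate
11 | methyl (1S,5R)-1-[(2R)-but-3-en-2-yl]-3-methyl-2-oxo-8-oxabicyclo[3.2.1]octane-6-carboxylate, mixed at C3 and C6, formed in the flask | COC(=O)C1C[C@@]2([C@H](C)C=C)O[C@@H]1CC(C)C2=O | intermediate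
12 | methyl (1S,3S,5R,6S)-1-[(2R)-but-3-en-2-yl]-3-methyl-2-oxo-8-oxabicyclo[3.2.1]octane-6-carboxylate (methyl equatorial, ester exo, both cis to the oxygen bridge) | COC(=O)[C@H]1C[C@@]2([C@H](C)C=C)O[C@@H]1C[C@H](C)C2=O | intermediate
13 | methyl (1S,3S,5R,6S)-1-[(2R)-but-3-en-2-yl]-2-ethenyl-2-hydroxy-3-methyl-8-oxabicyclo[3.2.1]octane-6-carboxylate, vinyl axial (cis to the oxygen bridge) | COC(=O)[C@H]1C[C@@]2([C@H](C)C=C)O[C@@H]1C[C@H](C)[C@]2(O)C=C | intermediate
14 | (1S,3S,5R,6S)-1-[(2R)-but-3-en-2-yl]-2-ethenyl-6-(2-hydroxypropan-2-yl)-3-methyl-8-oxabicyclo[3.2.1]octan-2-ol, vinyl axial | CC(C)(O)[C@H]1C[C@@]2([C@H](C)C=C)O[C@@H]1C[C@H](C)[C@]2(O)C=C | intermediate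
15 | 5,8-epoxyguai-2-ene-1,11-diol: C1 hydroxyl trans to the oxygen bridge; C10 methyl and C7 hydroxypropyl cis to it; C4 methyl trans to the bridge oxygen | CC(C)(O)[C@H]1C[C@@]23O[C@@H]1C[C@H](C)[C@]2(O)C=C[C@H]3C | intermediate
16 | 5,8-epoxy-11-hydroxyguai-1-en-3-one, configurations at C4, C5, C7, C8 and C10 as in 15 | CC(C)(O)[C@H]1C[C@@]23O[C@@H]1C[C@H](C)C2=CC(=O)[C@H]3C | intermediate
17 | 5,8-epoxy-11-hydroxyguaian-3-one, H-1 cis to the oxygen bridge, other centres as in 16 | CC(C)(O)[C@H]1C[C@@]23O[C@@H]1C[C@H](C)[C@H]2CC(=O)[C@H]3C | intermediate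
18 | (1R,7S,8R,10S)-8,11-dihydroxyguai-4-en-3-one | O[C@@H]1C[C@H](C)[C@H]2CC(=O)C(C)=C2C[C@@H]1C(C)(C)O | intermediate
19 | (1R,7S,8R,10S)-11-hydroxy-8-(methacryloyloxy)guai-4-en-3-one | C=C(C)C(=O)O[C@@H]1C[C@H](C)[C@H]2CC(=O)C(C)=C2C[C@@H]1C(C)(C)O | intermediate
20 | (1R,7S,8R,10S)-11-acetoxy-8-(methacryloyloxy)guai-4-en-3-one | C=C(C)C(=O)O[C@@H]1C[C@H](C)[C@H]2CC(=O)C(C)=C2C[C@@H]1C(C)(C)OC(C)=O | target

Total step count: 13. Longest linear sequence: 13 steps (1 → 20); 2 and 7 are commercial partners.

**Steps most likely to fail**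

Step 4. The C4 centre may discriminate poorly between the two faces of the ylide, because its out-of-plane groups (methyl and vinyl) are similar in size. Wrong-face adducts would then form in comparable amount and be lost on separation, and ylide dimerisation would take a further share. The fallback adds a second stereocontrol element on the dipolarophile and sets out from 6. Methyl (S)-lactate is acylated with acryloyl chloride (Et3N, CH2Cl2) to the chiral acrylate (S)-1-methoxy-1-oxopropan-2-yl acrylate F1, or its antipode if that proves the matched partner. F1 is used in place of 7 under the conditions of step 4, a cycloaddition of the kind known for lactate acrylates with the related oxidopyridinium ylides, and gives the lactate-ester cycloadduct F2. Reduction with LiBH(s-Bu)3 as in step 5 gives, through the lithium enolate F3, the lactate keto ester F4. NaOMe in MeOH then equilibrates C7 and C10 and at the same time exchanges the lactate for methoxide, so the route is rejoined at 12.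

Step 10. Hydrogen uptake at the hindered trisubstituted enone may be slow; some hydrogen may be delivered from the ethano-bridge face, giving the C1 epimer; and the allylic C5–O bond may be hydrogenolysed on palladium. The fallback replaces surface hydrogenation by hydride conjugate reduction and sets out from 16. Treatment with [(Ph3P)CuH]6 in wet benzene at 23 °C should deliver hydride to C1 from the open bridge-oxygen face and give the copper enolate F5, which is protonated in the flask at C2 to return to the route at 17, with no path to C–O cleavage.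

Step 13. The tertiary C11 hydroxyl, flanked by the cis C8 methacrylate, may resist acylation, or may eliminate to the isopropenyl compound under forcing conditions. The fallback installs the acetate before the bridge is opened and sets out from 17. Acetylation (Ac2O, DMAP, Et3N), now without a neighbouring ester, gives the 11-acetate F6. TMSOTf and Et3N (CH2Cl2, −78 → 0 °C) open the bridge through the silyl enol ether, as known for oxabicyclic ketones, so the C8 oxygen emerges silylated and no free alkoxide can take the acetyl group; this gives the 8-trimethylsilyloxy enone acetate F7. Dilute HCl in THF gives the 8-hydroxy 11-acetate F8, and acylation with methacrylic anhydride, DMAP and Et3N rejoins the route at 20.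

**Further compounds**

F1 | step 4 | (S)-1-methoxy-1-oxopropan-2-yl acrylate | C=CC(=O)O[C@@H](C)C(=O)OC
F2 | step 4 | (S)-1-methoxy-1-oxopropan-2-yl (1S,5R)-1-[(2R)-but-3-en-2-yl]-3-methyl-2-oxo-8-oxabicyclo[3.2.1]oct-3-ene-6-carboxylate, both C6 epimers | COC(=O)[C@H](C)OC(=O)C1C[C@@]2([C@H](C)C=C)O[C@@H]1C=C(C)C2=O
F3 | step 4 | lithium enolate from 1,4-reduction of F2 | COC(=O)[C@H](C)OC(=O)C1C[C@@]2([C@H](C)C=C)O[C@@H]1CC(C)=C2O[Li]
F4 | step 4 | (S)-1-methoxy-1-oxopropan-2-yl (1S,5R)-1-[(2R)-but-3-en-2-yl]-3-methyl-2-oxo-8-oxabicyclo[3.2.1]octane-6-carboxylate, mixed at C3 and C6 | COC(=O)[C@H](C)OC(=O)C1C[C@@]2([C@H](C)C=C)O[C@@H]1CC(C)C2=O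
F5 | step 10 | copper enolate (C3–OCu, C2=C3) of 17, phosphine ligands omitted | CC(C)(O)[C@H]1C[C@@]23O[C@@H]1C[C@H](C)[C@H]2C=C(O[Cu])[C@H]3C
F6 | step 13 | 11-acetoxy-5,8-epoxyguaian-3-one, configurations as in 17 | CC(=O)OC(C)(C)[C@H]1C[C@@]23O[C@@H]1C[C@H](C)[C@H]2CC(=O)[C@H]3C
F7 | step 13 | (1R,7S,8R,10S)-11-acetoxy-8-(trimethylsilyloxy)guai-4-en-3-one | C[Si](C)(C)O[C@@H]1C[C@H](C)[C@H]2CC(=O)C(C)=C2C[C@@H]1C(C)(C)OC(C)=O
F8 | step 13 | (1R,7S,8R,10S)-11-acetoxy-8-hydroxyguai-4-en-3-one | O[C@@H]1C[C@H](C)[C@H]2CC(=O)C(C)=C2C[C@@H]1C(C)(C)OC(C)=O
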